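**Retrosynthetic overview**

- The strategy rests on the only stereocentre: the (S)-carbinol carbon C16 of the C17 side chain (the CH3–CH(OH)– end, chain numbered from ring A outward). It is an unactivated methylene six CH2 groups beyond the C8=C9 (Z)-alkene and far from ring A, the resorcinol and the only ring. It is disconnected last, as C16–OH to C16–H, by an (ω-1)-selective P450 hydroxylation.
- This leaves the achiral deoxy alkenylresorcinol 9, which comes from its dimethyl ether 7 by O-demethylation.
- 7 is cut at the aryl–C1 bond: decarboxylative arylation of oleic acid (as its N-hydroxyphthalimide ester 3) with the arylzinc 6 from 1-bromo-3,5-dimethoxybenzene. Chain length and Z-alkene come intact from oleic acid.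
- Ring order: no ring is formed; ring A is bought.

Key step: step 5

Assumption: the enzyme of step 5 stands for the best member of a screened panel, with a CYP52M1-type fatty-acid (ω-1)-hydroxylase and its reductase partner as parent, evolved for substrate 9 if the wild type is not selective enough.

**Route**

Step 1
Reactants: 1 oleic acid [(9Z)-octadec-9-enoic acid]; 2 N-hydroxyphthalimide
Product: 3 1,3-dioxoisoindolin-2-yl (9Z)-octadec-9-enoate (redox-active ester of oleic acid)
Conditions: DIC, DMAP (cat.), CH2Cl2, rt
Reagents that add atoms: none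
Why: Carbodiimide (Steglich-type) esterification, in which DIC activates the carboxyl group and DMAP relays the acyl group to the N-hydroxy oxygen; the isolated Z-alkene is not involved.

Step 2
Reactants: 4 1-bromo-3,5-dimethoxybenzene
Product: 6 (3,5-dimethoxyphenyl)zinc chloride as its LiCl complex in THF (titrated and used as solution), via (3,5-dimethoxyphenyl)magnesium bromide 5 (not isolated)
Conditions: Mg turnings, LiCl, THF, rt; then ZnCl2 (THF), 0 °C to rt
Reagents that add atoms: zinc chloride, Cl[Zn]Cl; magnesium, [Mg] (retained only in intermediate 5)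
Why: LiCl-assisted magnesium insertion into the aryl C–Br bond (Grignard formation) followed by Mg-to-Zn transmetalation gives the arylzinc chloride that the nickel coupling needs; the methyl ethers are inert.

Step 3
Reactants: 3 1,3-dioxoisoindolin-2-yl (9Z)-octadec-9-enoate; 6 (3,5-dimethoxyphenyl)zinc chloride (3 equiv)
Product: 7 1-[(8Z)-heptadec-8-en-1-yl]-3,5-dimethoxybenzene
Conditions: NiCl2·glyme (20 mol %), 4,4′-di-tert-butyl-2,2′-bipyridine (40 mol %), THF/DMF, rt
Reagents that add atoms: none
Why: Nickel-catalysed decarboxylative Negishi-type arylation of a redox-active ester: electron transfer from low-valent nickel to the N-acyloxyphthalimide releases phthalimide anion and CO2, and the primary C17 radical is captured at arylnickel and reductively eliminated to the aryl–C1 bond; the radical centre is seven carbons from the alkene, so neither cyclisation nor loss of Z geometry is expected.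

Step 4
Reactants: 7 1-[(8Z)-heptadec-8-en-1-yl]-3,5-dimethoxybenzene
Product: 9 5-[(8Z)-heptadec-8-en-1-yl]benzene-1,3-diol, via 3-[(8Z)-heptadec-8-en-1-yl]-5-methoxyphenol 8 (not isolated)
Conditions: NaSEt (excess), DMF, 150 °C, argon; then aq. HCl
Reagents that add atoms: none
Why: Thiolate SN2 O-demethylation of aryl methyl ethers, in which ethanethiolate attacks each O–CH3 carbon and expels the phenoxide (the second cleavage, through monoether 8, needs the excess reagent and heat), while the non-conjugated Z-alkene offers the thiolate nothing to attack and the argon atmosphere keeps out thiyl radicals that could isomerise it.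

Step 5
Reactants: 9 5-[(8Z)-heptadec-8-en-1-yl]benzene-1,3-diol
Product: 10 Hansfordiol E, 5-[(8Z,16S)-16-hydroxyheptadec-8-en-1-yl]benzene-1,3-diol
Conditions: evolved CYP52M1-type heme-thiolate P450 monooxygenase with its NADPH–cytochrome P450 reductase (recombinant Saccharomyces cerevisiae microsomes), NADP+ (cat.), D-glucose, glucose dehydrogenase, air, potassium phosphate buffer pH 7.5, 2-hydroxypropyl-β-cyclodextrin, 30 °C; EtOAc extraction, chromatography
Reagents that add atoms: dioxygen, O=O
Why: Proposed new method: the enzyme's oxoiron porphyrin radical cation (tetravalent iron), formed from O2 and two NADPH-derived electrons, abstracts a hydrogen atom from C16, and the hydroxyiron species returns OH to the carbon radical before it can invert (oxygen rebound), so the C16–O bond forms with retention at the pro-S C–H bond while the second oxygen atom leaves as water. The closest known reaction is the (ω-1)-hydroxylation of oleic acid to 17-hydroxyoleic acid of the same (S) configuration by the CYP52M1 hydroxylase of sophorolipid-producing yeast, together with the ω-1 to ω-3 hydroxylation of fatty acids by CYP102A1; neither has been shown with a resorcinol in place of the carboxyl group. No ring is closed. The C16 stereocentre is controlled by the enzyme pocket alone, which should present only the pro-S hydrogen of C16 to the oxo ligand, since the substrate has no stereocentre of its own. The step needs site selectivity for C16 over C17, C15, the allylic C7 and C10 positions, the C8=C9 alkene and the electron-rich ring A; what the substrate contributes is that 9 is oleic acid with the carboxyl carbon exchanged for the aryl ipso carbon, so the (CH2)7 spacer, the Z-alkene kink and the nine-carbon tail are identical and the tail should sit in the same register over the heme, where the secondary C16–H bond is also weaker than the C17 methyl C–H bonds. Remaining errors (ω- or (ω-2)-hydroxylation, ketone formation, the wrong enantiomer) would have to be removed by screening homologues and by directed evolution of the channel-mouth residues that meet the resorcinol head.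

**Compound list**

1 | oleic acid, (9Z)-octadec-9-enoic acid | CCCCCCCC/C=C\CCCCCCCC(=O)O | starting material
2 | N-hydroxyphthalimide | O=C1c2ccccc2C(=O)N1O | starting material
3 | 1,3-dioxoisoindolin-2-yl (9Z)-octadec-9-enoate | CCCCCCCC/C=C\CCCCCCCC(=O)ON1C(=O)c2ccccc2C1=O | intermediate
4 | 1-bromo-3,5-dimethoxybenzene | COc1cc(Br)cc(OC)c1 | starting material
5 | (3,5-dimethoxyphenyl)magnesium bromide | COc1cc([Mg]Br)cc(OC)c1 | intermediate
6 | (3,5-dimethoxyphenyl)zinc chloride | COc1cc([Zn]Cl)cc(OC)c1 | intermediate
7 | 1-[(8Z)-heptadec-8-en-1-yl]-3,5-dimethoxybenzene | CCCCCCCC/C=C\CCCCCCCc1cc(OC)cc(OC)c1 | intermediate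
8 | 3-[(8Z)-heptadec-8-en-1-yl]-5-methoxyphenol | CCCCCCCC/C=C\CCCCCCCc1cc(O)cc(OC)c1 | intermediate
9 | 5-[(8Z)-heptadec-8-en-1-yl]benzene-1,3-diol | CCCCCCCC/C=C\CCCCCCCc1cc(O)cc(O)c1 | intermediate
10 | Hansfordiol E, 5-[(8Z,16S)-16-hydroxyheptadec-8-en-1-yl]benzene-1,3-diol | C[C@H](O)CCCCCC/C=C\CCCCCCCc1cc(O)cc(O)c1 | target

**Step count**

Total steps: 5. Longest linear sequence: 4 steps (1, 3, 4, 5 from oleic acid; equally 2, 3, 4, 5 from the aryl bromide).

**Steps most likely to fail**

Step 5 (proposed new method). The uncharged resorcinol head may not bind productively, so turnover stays low or uncoupled. Oxygen may be delivered to the wrong site (C17, C15, the allylic C7 or C10, the alkene or ring A) or to the pro-R hydrogen, and the carbinol may be over-oxidised to the ketone.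

Fallback, known chemistry, setting out from 7 and coming back at 10: the stereocentre is bought instead of made, and the C8=C9 bond is rebuilt by a Wittig reaction.
- Oxidative cleavage of 7 (OsO4 cat., NaIO4, 2,6-lutidine, dioxane/H2O) gives 8-(3,5-dimethoxyphenyl)octanal F1 beside nonanal.
- In parallel, 1-bromo-6-chlorohexane and Mg in THF give 6-chlorohexylmagnesium bromide F2. It opens commercial (S)-propylene oxide at the CH2 carbon (CuI cat., THF, −30 °C) to (2S)-9-chlorononan-2-ol F3, with the configuration untouched.
- NaI in acetone at reflux gives (2S)-9-iodononan-2-ol F4, and PPh3 in MeCN at reflux gives [(8S)-8-hydroxynonyl]triphenylphosphonium iodide F5.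
- Two equivalents of NaHMDS (THF, −78 to 0 °C) give sodium (2S)-9-(triphenyl-λ5-phosphanylidene)nonan-2-olate F6. With F1 at −78 °C it should give, as a lithium-free Z-selective Wittig reaction, (2S,9Z)-17-(3,5-dimethoxyphenyl)heptadec-9-en-2-ol F7.
- NaSEt in DMF as in step 4 then frees the resorcinol and gives 10.

Step 3. Acyl transfer from the activated ester to the arylzinc, biaryl homocoupling, and reduction or β-hydride loss at the alkyl–nickel stage may outrun the cross-coupling.

Fallback, setting out from 4 and coming back at 7: the aryl–chain bond is made by two-electron palladium chemistry on a short chain and the Z-alkene by Wittig olefination.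
- Sonogashira coupling of 4 with commercial oct-7-yn-1-ol (Pd(PPh3)2Cl2, CuI, Et3N, 70 °C) gives 8-(3,5-dimethoxyphenyl)oct-7-yn-1-ol F8.
- Hydrogenation (H2, Pd/C, EtOAc) gives 8-(3,5-dimethoxyphenyl)octan-1-ol F9.
- Dess–Martin oxidation (CH2Cl2, NaHCO3) gives 8-(3,5-dimethoxyphenyl)octanal F10, the same aldehyde as F1.
- Nonylidene(triphenyl)-λ5-phosphane F11, from commercial nonyltriphenylphosphonium bromide and NaHMDS in THF, adds to F10 at −78 °C and should give 7 with mainly Z geometry.

Step 4. The second demethylation may stall at monoether 8, or thiyl radicals formed from traces of oxygen may isomerise the Z-alkene at 150 °C.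

Fallback, setting out from 3 and coming back at 9: the phenols are carried as silyl ethers, so deprotection becomes a fluoride cleavage at 0 °C.
- Commercial 5-bromobenzene-1,3-diol is silylated (TBSCl, imidazole, DMF) to 1-bromo-3,5-bis(tert-butyldimethylsilyloxy)benzene F12.
- Mg/LiCl gives the Grignard reagent [3,5-bis(tert-butyldimethylsilyloxy)phenyl]magnesium bromide F13, and ZnCl2 converts it into [3,5-bis(tert-butyldimethylsilyloxy)phenyl]zinc chloride F14, both as in step 2.
- Coupling of F14 with 3 under the conditions of step 3 gives 1,3-bis(tert-butyldimethylsilyloxy)-5-[(8Z)-heptadec-8-en-1-yl]benzene F15.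
- TBAF buffered with AcOH in THF at 0 °C gives 9.

**Further compounds**

F1 | step 5 | 8-(3,5-dimethoxyphenyl)octanal | COc1cc(CCCCCCCC=O)cc(OC)c1
F2 | step 5 | 6-chlorohexylmagnesium bromide | ClCCCCCC[Mg]Br
F3 | step 5 | (2S)-9-chlorononan-2-ol | C[C@H](O)CCCCCCCCl
F4 | step 5 | (2S)-9-iodononan-2-ol | C[C@H](O)CCCCCCCI
F5 | step 5 | [(8S)-8-hydroxynonyl]triphenylphosphonium iodide | C[C@H](O)CCCCCCC[P+](c1ccccc1)(c1ccccc1)c1ccccc1.[I-]
F6 | step 5 | sodium (2S)-9-(triphenyl-λ5-phosphanylidene)nonan-2-olate | C[C@H]([O-])CCCCCCC=P(c1ccccc1)(c1ccccc1)c1ccccc1.[Na+]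
F7 | step 5 | (2S,9Z)-17-(3,5-dimethoxyphenyl)heptadec-9-en-2-ol | C[C@H](O)CCCCCC/C=C\CCCCCCCc1cc(OC)cc(OC)c1
F8 | step 3 | 8-(3,5-dimethoxyphenyl)oct-7-yn-1-ol | COc1cc(C#CCCCCCCO)cc(OC)c1
F9 | step 3 | 8-(3,5-dimethoxyphenyl)octan-1-ol | COc1cc(CCCCCCCCO)cc(OC)c1
F10 | step 3 | 8-(3,5-dimethoxyphenyl)octanal | COc1cc(CCCCCCCC=O)cc(OC)c1
F11 | step 3 | nonylidene(triphenyl)-λ5-phosphane | CCCCCCCCC=P(c1ccccc1)(c1ccccc1)c1ccccc1
F12 | step 4 | 1-bromo-3,5-bis(tert-butyldimethylsilyloxy)benzene | CC(C)(C)[Si](C)(C)Oc1cc(Br)cc(O[Si](C)(C)C(C)(C)C)c1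
F13 | step 4 | [3,5-bis(tert-butyldimethylsilyloxy)phenyl]magnesium bromide | CC(C)(C)[Si](C)(C)Oc1cc([Mg]Br)cc(O[Si](C)(C)C(C)(C)C)c1
F14 | step 4 | [3,5-bis(tert-butyldimethylsilyloxy)phenyl]zinc chloride | CC(C)(C)[Si](C)(C)Oc1cc([Zn]Cl)cc(O[Si](C)(C)C(C)(C)C)c1
F15 | step 4 | 1,3-bis(tert-butyldimethylsilyloxy)-5-[(8Z)-heptadec-8-en-1-yl]benzene | CCCCCCCC/C=C\CCCCCCCc1cc(O[Si](C)(C)C(C)(C)C)cc(O[Si](C)(C)C(C)(C)C)c1
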